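**Plan**

1. Locants: unprimed = methylated flavone unit (rings A and C), C1'–C6' = its ring B, double-primed = apigenin unit. First cut: ring C at O1–C2 and C2–C3 (cyclodehydration, Baker–Venkataraman shift), giving benzoic acid 15 and acetophenone 20.
2. Second cut: ring B at C1'–C2' and C5'–C6', giving 2-siloxy-3-aryl diene 9 and methyl propiolate 10. This works because ring B is a 1,2,4-trisubstituted benzene with its oxygen on C4' para to C1' and ortho to the biaryl carbon C3', which is the pattern such a diene and a propiolate deliver.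
3. Third cut: the C3'–C8'' bond is never made by coupling; C3' reaches C8'' as the central carbon of an allyl group moved from O7'' by Claisen rearrangement of apigenin allyl ether 3.
4. Forward: apigenin is used intact, and its C8'' chain is grown (allyl, acetonyl, enone, siloxydiene). Ring B is then closed by cycloaddition and dehydrogenation, ring C by acyl shift and cyclodehydration onto ring A (from 2,6-dimethoxytoluene), and BCl3 unmasks the phenols.
5. Stereochemistry: the target has no stereocentre, so nothing has to be set.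

Key step: step 7

Assumption: the C3'–C8'' biaryl axis carries no descriptor in the target and is treated as configurationally undefined.
Abbreviation: Ar = 5,7-bis(benzyloxy)-2-[4-(benzyloxy)phenyl]-4-oxochromen-8-yl (the tri-O-benzylapigenin-8-yl group).

**Route**

Step 1
Reactants: 1 apigenin; 2 allyl bromide
Product: 3 7-O-allylapigenin [5-hydroxy-2-(4-hydroxyphenyl)-7-(prop-2-enyloxy)chromen-4-one]
Conditions: 2 (1.05 equiv), K2CO3 (1.0 equiv), DMF, 25 °C
Reagents that add atoms: none
Why: Williamson etherification; the 7-hydroxyl, para to the pyranone carbonyl, is the most acidic phenol of apigenin and the 5-hydroxyl is held in a hydrogen bond to C4=O, so one equivalent of base and halide should alkylate O7 first.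

Step 2
Reactants: 3 7-O-allylapigenin
Product: 4 8-allylapigenin [5,7-dihydroxy-2-(4-hydroxyphenyl)-8-(prop-2-enyl)chromen-4-one]
Conditions: N,N-diethylaniline, 200 °C
Reagents that add atoms: none
Why: Aromatic Claisen rearrangement; the [3,3]-sigmatropic shift moves the allyl group from O7 to an ortho carbon, and C8 is expected to be preferred over C6 because the C7–C8 bond of a 7-oxybenzopyran-4-one has the greater double-bond character, any C6 isomer being removed by chromatography.

Step 3
Reactants: 4 8-allylapigenin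
Product: 5 8-allyl-5,7,4'-tri-O-benzylapigenin [5,7-bis(benzyloxy)-2-[4-(benzyloxy)phenyl]-8-(prop-2-enyl)chromen-4-one]
Conditions: BnBr (4 equiv), K2CO3, Bu4NI (cat.), DMF, 70 °C
Reagents that add atoms: benzyl bromide, BrCc1ccccc1
Why: Williamson ether synthesis; warm carbonate in DMF should also alkylate the hydrogen-bonded 5-hydroxyl, and capping O7 prevents oxypalladation of the allyl group to a dihydrobenzofuran in the next step.

Step 4
Reactants: 5 8-allyl-5,7,4'-tri-O-benzylapigenin
Product: 6 8-acetonyl flavone [5,7-bis(benzyloxy)-2-[4-(benzyloxy)phenyl]-8-(2-oxopropyl)chromen-4-one]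
Conditions: PdCl2 (10 mol %), CuCl (1 equiv), O2 (1 atm), DMF/H2O 7:1, 25 °C
Reagents that add atoms: water, O
Why: Tsuji–Wacker oxidation; Markovnikov hydroxypalladation of the terminal alkene and β-hydride elimination should give the methyl ketone, as is usual for allylarenes, while benzyl ethers and the flavone are inert.

Step 5
Reactants: 6 8-acetonyl flavone
Product: 8 enone [5,7-bis(benzyloxy)-2-[4-(benzyloxy)phenyl]-8-(3-oxobut-1-en-2-yl)chromen-4-one], via Mannich base 7 (not isolated)
Conditions: CH2(NMe2)2 (3 equiv), Ac2O (4 equiv), DMF, 60 °C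
Reagents that add atoms: bis(dimethylamino)methane, CN(C)CN(C)C
Why: Mannich methylenation; the reagent pair generates Me2N=CH2+ in the flask, the more acidic benzylic enol should add to it to give 7, and loss of dimethylamine (trapped as its acetamide) leaves the α-methylene ketone, a transformation known for arylacetones.

Step 6
Reactants: 8 enone
Product: 9 siloxydiene [8-[3-(tert-butyldimethylsilyloxy)buta-1,3-dien-2-yl]-5,7-bis(benzyloxy)-2-[4-(benzyloxy)phenyl]chromen-4-one]
Conditions: TBSOTf (1.3 equiv), Et3N (2 equiv), CH2Cl2, 0 °C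
Reagents that add atoms: tert-butyldimethylsilyl trifluoromethanesulfonate, CC(C)(C)[Si](C)(C)OS(=O)(=O)C(F)(F)F
Why: Soft enolisation and O-silylation of a methyl ketone; the only α-hydrogens are those of the methyl group, so only the cross-conjugated 2-siloxy-1,3-diene can form.

Step 7
Reactants: 9 siloxydiene; 10 methyl propiolate
Product: 12 methyl 4-(tert-butyldimethylsilyloxy)-3-Ar-benzoate, via cyclohexa-1,4-diene adduct 11 (not isolated)
Conditions: 10 (5 equiv), toluene, 110 °C, sealed tube; then DDQ (1.2 equiv), 25 °C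
Reagents that add atoms: none
Why: The electron-rich 2-siloxydiene and the electron-poor alkyne should combine in a concerted normal-demand [4+2] cycloaddition (Diels–Alder reaction of a 2-siloxybutadiene with an acetylenic ester), after which DDQ takes a hydride from one doubly allylic CH2 of 11 and a proton from the other, aromatising the ring with the silyl ether intact. Ring B is closed intermolecularly as a six-membered carbocycle by formation of C1'–C2' and C5'–C6' in the same event. No stereocentre is created, and the two sp3 carbons of 11 are erased by the dehydrogenation. The step needs regioselectivity: the diene terminus next to the siloxy carbon has the largest HOMO coefficient and should bond to the β-carbon of the propiolate, placing the ester para to the siloxy group, while the aryl group on the other internal carbon is twisted out of the diene plane by its two ortho substituents and should exert little competing bias. It also needs chemoselectivity in the oxidation, which the far greater hydride-donor ability of the cyclohexadiene over the benzyl ethers should secure at room temperature. The small linear dienophile attacks the two unhindered CH2 termini, so the perpendicular flavone should not block it.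

Step 8
Reactants: 12 methyl 4-(tert-butyldimethylsilyloxy)-3-Ar-benzoate
Product: 14 methyl 4-(benzyloxy)-3-Ar-benzoate, via phenol 13 (not isolated)
Conditions: CsF (2 equiv), BnBr (1.5 equiv), DMF, 25 °C
Reagents that add atoms: benzyl bromide, BrCc1ccccc1
Why: One-pot silyl-to-benzyl ether exchange (fluoride desilylation, then Williamson alkylation of the caesium phenoxide), giving a phenol protecting group that survives the basic acyl shift to come.

Step 9
Reactants: 14 methyl 4-(benzyloxy)-3-Ar-benzoate
Product: 15 4-(benzyloxy)-3-Ar-benzoic acid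
Conditions: LiOH·H2O (3 equiv), THF/MeOH/H2O, 40 °C; then 1 M HCl
Reagents that add atoms: lithium hydroxide, [Li+].[OH-]
Why: Saponification of a methyl benzoate; benzyl ethers are stable to hydroxide and the mild temperature should keep the pyranone ring closed.

Step 10
Reactants: 16 2,6-dimethoxytoluene
Product: 18 3,5-dimethoxy-4-methylphenol, via aryl pinacol boronate 17 (not isolated)
Conditions: B2pin2 (0.55 equiv), [Ir(OMe)(cod)]2 (1.5 mol %), 4,4'-di-tert-butyl-2,2'-bipyridine (3 mol %), THF, 80 °C; then aq. NaOH, H2O2, 0 °C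
Reagents that add atoms: bis(pinacolato)diboron, CC1(C)OB(OC1(C)C)B1OC(C)(C)C(C)(C)O1 (boryl group of 17); hydrogen peroxide, OO (phenol oxygen of 18)
Why: Sterically controlled C–H borylation catalysed by [Ir(OMe)(cod)]2 should select C4 of 16, the only C–H without an ortho substituent, and peroxide oxidation of the boronate (aryl shift from boron to oxygen) installs the third oxygen of the phloroglucinol pattern.

Step 11
Reactants: 18 3,5-dimethoxy-4-methylphenol
Product: 20 1-(6-hydroxy-2,4-dimethoxy-3-methylphenyl)ethanone, via aryl acetate 19 (not isolated)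
Conditions: Ac2O (1.5 equiv), BF3·OEt2, 80 °C; then aq. NaOAc
Reagents that add atoms: acetic anhydride, CC(=O)OC(C)=O
Why: O-Acetylation followed by BF3-promoted Fries rearrangement; the acyl group can only move to the two equivalent positions ortho to the phenol because the para position carries the methyl group, and BF3 is mild enough to leave both methyl ethers in place.

Step 12
Reactants: 15 4-(benzyloxy)-3-Ar-benzoic acid; 20 1-(6-hydroxy-2,4-dimethoxy-3-methylphenyl)ethanone
Product: 21 2-acetyl-3,5-dimethoxy-4-methylphenyl 4-(benzyloxy)-3-Ar-benzoate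
Conditions: DCC (1.2 equiv), DMAP (cat.), CH2Cl2, 25 °C
Reagents that add atoms: none
Why: Steglich esterification; DCC activates the acid and DMAP transfers the acyl group to the hydrogen-bonded phenol, the usual way to the O-aroyl acetophenone needed for the acyl shift.

Step 13
Reactants: 21 2-acetyl-3,5-dimethoxy-4-methylphenyl 4-(benzyloxy)-3-Ar-benzoate
Product: 22 1-(6-hydroxy-2,4-dimethoxy-3-methylphenyl)-3-[4-(benzyloxy)-3-Ar-phenyl]propane-1,3-dione
Conditions: LiN(SiMe3)2 (3 equiv), THF, −78 → 0 °C; then AcOH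
Reagents that add atoms: none
Why: Baker–Venkataraman rearrangement; the lithium enolate of the acetyl group attacks the neighbouring aryl ester intramolecularly, moving the aroyl group from oxygen to carbon and forming C2–C3.

Step 14
Reactants: 22 the 1,3-diketone
Product: 23 5,7-dimethoxy-6-methyl-2-[4-(benzyloxy)-3-Ar-phenyl]chromen-4-one (protected biflavone)
Conditions: NaOAc, AcOH, 100 °C
Reagents that add atoms: none
Why: Cyclodehydration of an o-hydroxyaryl 1,3-diketone; the single free phenol adds to the distal carbonyl and water is lost to close ring C at O1–C2, buffered acetic acid being chosen to spare the acid-sensitive peri benzyl ether.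

Step 15
Reactants: 23 protected biflavone
Product: 24 CNP0113589.0 (6-methyl-7-O-methylamentoflavone)
Conditions: BCl3 (excess), C6HMe5, CH2Cl2, −78 → 0 °C; then MeOH, H2O
Reagents that add atoms: none
Why: Lewis-acid ether cleavage; BCl3 should remove the four benzyl groups with pentamethylbenzene as cation scavenger and, through chelation to the C4 carbonyl, the peri 5-methyl ether, whereas the unchelated 7-methyl ether is not expected to react at or below 0 °C.

**Compound list**

1 | apigenin | O=c1cc(-c2ccc(O)cc2)oc2cc(O)cc(O)c12 | starting material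
2 | allyl bromide | C=CCBr | starting material
3 | 7-O-allylapigenin | O=c1cc(-c2ccc(O)cc2)oc2cc(OCC=C)cc(O)c12 | intermediate
4 | 8-allylapigenin | O=c1cc(-c2ccc(O)cc2)oc2c(CC=C)c(O)cc(O)c12 | intermediate
5 | 8-allyl-5,7,4'-tri-O-benzylapigenin | O=c1cc(-c2ccc(OCc3ccccc3)cc2)oc2c(CC=C)c(OCc3ccccc3)cc(OCc3ccccc3)c12 | intermediate
6 | 5,7-bis(benzyloxy)-2-[4-(benzyloxy)phenyl]-8-(2-oxopropyl)chromen-4-one | O=c1cc(-c2ccc(OCc3ccccc3)cc2)oc2c(CC(C)=O)c(OCc3ccccc3)cc(OCc3ccccc3)c12 | intermediate
7 | 5,7-bis(benzyloxy)-2-[4-(benzyloxy)phenyl]-8-[1-(dimethylamino)-3-oxobutan-2-yl]chromen-4-one (Mannich base, racemic) | O=c1cc(-c2ccc(OCc3ccccc3)cc2)oc2c(C(CN(C)C)C(C)=O)c(OCc3ccccc3)cc(OCc3ccccc3)c12 | intermediate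
8 | 5,7-bis(benzyloxy)-2-[4-(benzyloxy)phenyl]-8-(3-oxobut-1-en-2-yl)chromen-4-one | O=c1cc(-c2ccc(OCc3ccccc3)cc2)oc2c(C(=C)C(C)=O)c(OCc3ccccc3)cc(OCc3ccccc3)c12 | intermediate
9 | 8-[3-(tert-butyldimethylsilyloxy)buta-1,3-dien-2-yl]-5,7-bis(benzyloxy)-2-[4-(benzyloxy)phenyl]chromen-4-one | C=C(O[Si](C)(C)C(C)(C)C)C(=C)c1c(OCc2ccccc2)cc(OCc2ccccc2)c2c(=O)cc(-c3ccc(OCc4ccccc4)cc3)oc12 | intermediate
10 | methyl propiolate | C#CC(=O)OC | starting material
11 | methyl 4-(tert-butyldimethylsilyloxy)-5-Ar-cyclohexa-1,4-diene-1-carboxylate | COC(=O)C1=CCC(O[Si](C)(C)C(C)(C)C)=C(c2c(OCc3ccccc3)cc(OCc3ccccc3)c3c(=O)cc(-c4ccc(OCc5ccccc5)cc4)oc23)C1 | intermediate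
12 | methyl 4-(tert-butyldimethylsilyloxy)-3-Ar-benzoate | COC(=O)c1ccc(O[Si](C)(C)C(C)(C)C)c(-c2c(OCc3ccccc3)cc(OCc3ccccc3)c3c(=O)cc(-c4ccc(OCc5ccccc5)cc4)oc23)c1 | intermediate
13 | methyl 4-hydroxy-3-Ar-benzoate (caesium salt in the flask) | COC(=O)c1ccc(O)c(-c2c(OCc3ccccc3)cc(OCc3ccccc3)c3c(=O)cc(-c4ccc(OCc5ccccc5)cc4)oc23)c1 | intermediate
14 | methyl 4-(benzyloxy)-3-Ar-benzoate | COC(=O)c1ccc(OCc2ccccc2)c(-c2c(OCc3ccccc3)cc(OCc3ccccc3)c3c(=O)cc(-c4ccc(OCc5ccccc5)cc4)oc23)c1 | intermediate
15 | 4-(benzyloxy)-3-Ar-benzoic acid | OC(=O)c1ccc(OCc2ccccc2)c(-c2c(OCc3ccccc3)cc(OCc3ccccc3)c3c(=O)cc(-c4ccc(OCc5ccccc5)cc4)oc23)c1 | intermediate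
16 | 2,6-dimethoxytoluene | Cc1c(OC)cccc1OC | starting material
17 | 2-(3,5-dimethoxy-4-methylphenyl)-4,4,5,5-tetramethyl-1,3,2-dioxaborolane | Cc1c(OC)cc(B2OC(C)(C)C(C)(C)O2)cc1OC | intermediate
18 | 3,5-dimethoxy-4-methylphenol | Cc1c(OC)cc(O)cc1OC | intermediate
19 | 3,5-dimethoxy-4-methylphenyl acetate | CC(=O)Oc1cc(OC)c(C)c(OC)c1 | intermediate
20 | 1-(6-hydroxy-2,4-dimethoxy-3-methylphenyl)ethanone | CC(=O)c1c(O)cc(OC)c(C)c1OC | intermediate
21 | 2-acetyl-3,5-dimethoxy-4-methylphenyl 4-(benzyloxy)-3-Ar-benzoate | CC(=O)c1c(OC(=O)c2ccc(OCc3ccccc3)c(-c3c(OCc4ccccc4)cc(OCc4ccccc4)c4c(=O)cc(-c5ccc(OCc6ccccc6)cc5)oc34)c2)cc(OC)c(C)c1OC | intermediate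
22 | 1-(6-hydroxy-2,4-dimethoxy-3-methylphenyl)-3-[4-(benzyloxy)-3-Ar-phenyl]propane-1,3-dione | COc1cc(O)c(C(=O)CC(=O)c2ccc(OCc3ccccc3)c(-c3c(OCc4ccccc4)cc(OCc4ccccc4)c4c(=O)cc(-c5ccc(OCc6ccccc6)cc5)oc34)c2)c(OC)c1C | intermediate
23 | 5,7-dimethoxy-6-methyl-2-[4-(benzyloxy)-3-Ar-phenyl]chromen-4-one | COc1cc2oc(-c3ccc(OCc4ccccc4)c(-c4c(OCc5ccccc5)cc(OCc5ccccc5)c5c(=O)cc(-c6ccc(OCc7ccccc7)cc6)oc45)c3)cc(=O)c2c(OC)c1C | intermediate
24 | CNP0113589.0 (6-methyl-7-O-methylamentoflavone) | COc1cc2oc(-c3ccc(O)c(-c4c(O)cc(O)c5c(=O)cc(-c6ccc(O)cc6)oc45)c3)cc(=O)c2c(O)c1C | target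

**Step count and risks**

Total steps: 15. Longest linear sequence: 13 (steps 1–9 and 12–15, from apigenin); the acetophenone branch is steps 10–11.

Steps most likely to fail:

Step 7. The cycloaddition at the congested diene may be slow enough that the enol silane is lost on heating, or some ester may end up meta to the siloxy group. The fallback makes the biaryl bond by Suzuki–Miyaura coupling; it sets out from apigenin 1 and rejoins the route at benzoate 14. Apigenin would be perbenzylated (BnBr, K2CO3, DMF) to 5,7,4'-tri-O-benzylapigenin F1 and iodinated at C8, the site known to react in 5,7-dialkoxyflavones (I2, CF3CO2Ag, CH2Cl2), to give 8-iodo-5,7,4'-tri-O-benzylapigenin F2. Commercial methyl 3-bromo-4-hydroxybenzoate would be benzylated to methyl 4-(benzyloxy)-3-bromobenzoate F3 and borylated (B2pin2, PdCl2(dppf), KOAc, dioxane) to methyl 4-(benzyloxy)-3-(4,4,5,5-tetramethyl-1,3,2-dioxaborolan-2-yl)benzoate F4. Coupling of F2 with F4 (Pd(PPh3)4, K2CO3, DMF/H2O, 90 °C) should give 14. This path also bypasses steps 1 to 6 and 8.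

Step 5. Aminomethylation may occur at the methyl group instead of the hindered benzylic carbon, or the enone may oligomerise under the warm Mannich conditions. The fallback fixes the regiochemistry in an isolated enol silane; it sets out from ketone 6 and rejoins at enone 8. Thermodynamic silylation (Me3SiCl, Et3N, DMF, 80 °C) should give the conjugated (Z)-trimethylsilyl enol ether F5. Its reaction with Me2N=CH2+ I− in CH2Cl2 at 25 °C would give Mannich base 7, here isolated. Quaternisation with MeI to the trimethylammonium iodide F6 and elimination with aqueous NaHCO3 at 25 °C should then deliver 8 without heating.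

Step 1. Alkylation may spill over to the 4'-phenol and give the bis-allyl ether. The fallback differentiates the phenols through their acetates; it sets out from apigenin 1 and rejoins at allyl ether 3. Peracetylation (Ac2O, pyridine) gives apigenin triacetate F7, whose 7-acetate, the most electrophilic, is removed selectively (PhSH, imidazole, N-methylpyrrolidone, 0 °C) to give 5,4'-di-O-acetylapigenin F8. Allylation of the single free phenol (allyl bromide, K2CO3, acetone) gives 7-O-allyl-5,4'-di-O-acetylapigenin F9, and methanolysis (K2CO3, MeOH, 0 °C) returns 3.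

Further compounds
F1 | step 7 | 5,7,4'-tri-O-benzylapigenin | O=c1cc(-c2ccc(OCc3ccccc3)cc2)oc2cc(OCc3ccccc3)cc(OCc3ccccc3)c12
F2 | step 7 | 8-iodo-5,7,4'-tri-O-benzylapigenin | O=c1cc(-c2ccc(OCc3ccccc3)cc2)oc2c(I)c(OCc3ccccc3)cc(OCc3ccccc3)c12
F3 | step 7 | methyl 4-(benzyloxy)-3-bromobenzoate | COC(=O)c1ccc(OCc2ccccc2)c(Br)c1
F4 | step 7 | methyl 4-(benzyloxy)-3-(4,4,5,5-tetramethyl-1,3,2-dioxaborolan-2-yl)benzoate | COC(=O)c1ccc(OCc2ccccc2)c(B2OC(C)(C)C(C)(C)O2)c1
F5 | step 5 | 5,7-bis(benzyloxy)-2-[4-(benzyloxy)phenyl]-8-[(Z)-2-(trimethylsilyloxy)prop-1-enyl]chromen-4-one | O=c1cc(-c2ccc(OCc3ccccc3)cc2)oc2c(/C=C(/C)O[Si](C)(C)C)c(OCc3ccccc3)cc(OCc3ccccc3)c12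
F6 | step 5 | [2-Ar-3-oxobutyl]trimethylammonium iodide (racemic) | C[N+](C)(C)CC(C(C)=O)c1c(OCc2ccccc2)cc(OCc2ccccc2)c2c(=O)cc(-c3ccc(OCc4ccccc4)cc3)oc12.[I-]
F7 | step 1 | apigenin 5,7,4'-triacetate | CC(=O)Oc1ccc(-c2cc(=O)c3c(OC(C)=O)cc(OC(C)=O)cc3o2)cc1
F8 | step 1 | 5,4'-di-O-acetylapigenin | CC(=O)Oc1ccc(-c2cc(=O)c3c(OC(C)=O)cc(O)cc3o2)cc1
F9 | step 1 | 7-O-allyl-5,4'-di-O-acetylapigenin | CC(=O)Oc1ccc(-c2cc(=O)c3c(OC(C)=O)cc(OCC=C)cc3o2)cc1
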